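## Analysis of the target

The target is a p-terphenyl whose central benzene ring (ring B, C1 to C6) is fully substituted: (2Z,4S,5S)-4,5-epoxyhex-2-enoyloxy groups at C1 and C2, 4-hydroxyphenyl rings (rings A and C) at C3 and C6, and free hydroxyls at C4 and C5. The molecule is C2-symmetric, so every operation on the core can be run twofold. The four stereocentres sit in two trans-disubstituted oxiranes, 4S,5S in each chain; within a chain the two centres are vicinal and locked by the three-membered ring, while the two chains are too far apart to influence each other, so both must come from one enantiopure acyl fragment. Sensitive groups are the aryl ester links (activated towards base and nucleophiles), the Z-enoate double bonds (isomerisation by reversible conjugate addition), the vinyl epoxides (acid, zerovalent palladium, hydrogenation) and the electron-rich ring B (oxidation to a quinone). The carbon skeleton is simple; the difficulty is to tell apart the ortho oxygen pairs O1/O2 and O4/O5, which are alike in the bare core, and to deprotect at the end without harming the epoxy enoates. The plan rests on C4 and C5 being two adjacent oxygen-bearing ring carbons: the C4–C5 bond is an acyloin-type bond, so ring B can be closed there from an open six-carbon chain whose two inner carbons (later C1 and C2) already carry differently protected oxygens. This closure is the reverse of the oxidative ring opening by which fungi convert terphenylquinones into pulvinic acids.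

## Retrosynthetic reasoning

**22 from 21.** The last bonds cut are the four aryl O–Si bonds. Silyl ethers are the only phenol protection that a buffered, non-basic fluoride source removes without touching aryl esters, Z-alkenes or oxiranes. All four spectator phenols of 21 are therefore silylated, and the forward step must cleave two bulky and two smaller aryl silyl ethers and nothing else.

**21 from 13 and 19.** Cutting the two ester C–O bonds separates the core diol 13 from two equivalents of the carboxylate 19, which is activated as the mixed anhydride 20. Placing this cut late keeps the epoxides and Z-alkenes away from hydride, hydrogen and carbene chemistry. The forward reaction must acylate two neighbouring, hindered phenols without Z to E drift.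

**13 from 12 from 11.** These are protecting-group transfers. The catechol of 11 is capped with silyl groups (12), and the two benzyl ethers are then removed by hydrogenolysis (13) while no alkene is yet present. The oxygen pattern of 11 is thereby translated into "silyl = free in 22" and "benzyl = acylated in 22".

**11 from 9 (key disconnection).** The bond cut is the C–C bond between the two hydroxylated carbons of 11 (C4–C5 of the target). It is cut there because this is the only ring bond whose cleavage gives two carbons at the same (aldehyde) oxidation level and a symmetric, open-chain precursor. It also sorts the four oxygens into two formyl oxygens and two enol-ether oxygens. The forward reaction must turn one formyl carbon of 9 into a nucleophile that attacks the other, giving the acyloin 10, whose aromatisation makes the closure irreversible.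

**9 from 7.** A functional-group change: each formyl group comes from a nitrile through the aldimine 8. The nitrile survives the base and alkylation steps before it and reaches the aldehyde in one reduction, without an alcohol stage.

**7 from 5 and 6.** The two enol O–benzyl bonds are cut. Compound 5 is a bis-enol whose oxygens are the natural nucleophiles, and two molecules of 6 supply the benzyl groups that mark the later acyloxy pair at the outset.

**5 from 2 and 3; 2 from 1.** The two C–C bonds between the benzylic carbons and the oxalyl carbons are cut. A twofold Claisen-type condensation (through 4) assembles all six chain carbons and both aryl rings from one C2 electrophile and two identical nucleophiles. Compound 2 is the silyl ether of commercial 1.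

**19 from 18; 18 from 17 and 16; 17 from 15; 15 from 14.** The carboxylate comes from the methyl ester 18 without passing through the free acid. The Z-alkene of 18 is cut by olefination logic into the epoxy aldehyde 17 and the phosphonate 16. Both oxirane C–O bonds, and with them all stereocentres, go back to one asymmetric epoxidation of the allylic alcohol 14.

## Alternatives that were turned down

Alternative 1: The disconnection is at the two C–O bonds of the second oxygen pair on a finished terphenyl catechol, 3,6-bis(4-methoxyphenyl)benzene-1,2-diol A2. Forward, the catechol A2 is oxidised by a periodate in the alcohol whose alkoxy groups are wanted. The o-quinone takes up the alcohol at C4, is re-oxidised, and takes up a second molecule at C5, which leads to 4,5-dimethoxy-3,6-bis(4-methoxyphenyl)-1,2-benzoquinone A1 as the product of the key step.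
- For: the catechol A2 is available convergently by cross-coupling, the only free ring positions are the ones to be oxygenated, and oxidative dialkoxylation of o-quinones is established on simple catechols. On precedent this key step is stronger than the chosen one.
- Against: every oxygen to be unmasked later is a methyl ether. The two ring-B methyl ethers would have to be cleaved beside the two anisoles, and the anisoles would have to be cleaved at the very end next to epoxy enoate esters, which Lewis-acid demethylation does not allow. Hydrolysing the vinylogous-ester methoxy groups of A1 at the quinone stage is no escape: the product is a tautomer of the symmetrical 2,5-dihydroxy-3,6-bis(4-methoxyphenyl)-1,4-benzoquinone A3 and in the quinone A3 the ortho sorting of the oxygens is lost.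
- Comparison: the chosen strategy accepts an unprecedented ring closure but delivers 11 with benzyl and silyl groups already placed for a mild endgame.

Alternative 2: The disconnection is at the four C–O bonds of the two oxiranes, made last on the bis[(2Z,4E)-hexa-2,4-dienoate] A5 of the silyl-protected core. Forward, a chiral dioxirane, generated from a carbohydrate-derived ketone catalyst and a peroxymonosulfate oxidant, epoxidises both γ,δ-double bonds of the tetraene A5 to give the tetrakis(tert-butyldimethylsilyl) ether A4 of the target.
- For: the three-step branch 14 to 19 and the lactonisation-prone carboxylate disappear. Both stereocentre pairs are set catalytically, and dioxiranes reliably prefer the remote, more electron-rich alkene of a dienoate. On side-chain step economy it is stronger.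
- Against: it is only an endgame and presupposes a differentiated core such as 13, so it leaves the main problem open. The epoxidation medium is aqueous and basic, which endangers the aryl esters and aryl silyl ethers of A5. The oxidant is electrophilic and ring B is a hexa-oxygenated arene. Two independent face selections on one molecule cannot be purified in between, so any wrong selection appears as a diastereomer of A4 at the last stage.
- Comparison: the chosen route sets the stereocentres on the small alcohol 14 by a reaction of predictable sense, allows the purity of 15 or 18 to be checked before coupling, and lets no oxidant meet the core.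

Alternative 3: The disconnection is at two ring C–C bonds (C2–C3 and C5–C6 of a quinone). Forward, two molecules of an arylpyruvic thioester, taken here as S-ethyl 3-[4-(triisopropylsilyloxy)phenyl]-2-oxopropanethioate A7, are joined head to tail under soft enolisation (a magnesium halide with a tertiary amine). Each benzylic carbon acylates the thioester of the partner, and the ring closes as 2,5-bis[4-(triisopropylsilyloxy)phenyl]-3,6-dihydroxy-1,4-benzoquinone A6 in one operation.
- For: one step forms two C–C bonds and the ring from two identical C9 units, along the biosynthetic line. In step count to the C18 skeleton it clearly beats the five steps needed here to reach 11.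
- Against: the ketone carbonyl of A7 is more electrophilic than its thioester, so aldol-type dimerisation is expected to compete with the double acyl transfer, and the non-enzymatic version is unproven. The quinone A6 also sorts its oxygens the wrong way: a para pair of carbonyls and a para pair of hydroxyls, so each ortho pair holds one of each. After reduction the two ortho pairs are identical and could only be separated by a statistical mono-protection.
- Comparison: the chosen strategy is longer to the ring but distinguishes the ortho pairs by construction, and its ring closure is intramolecular.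

Key step: step 5

Remarks on the chemistry:
- Compounds 7, 8 and 9 are drawn as the 2E,4E isomers, the arrangement expected on steric grounds. Other geometric isomers, if formed, are assumed to be carried along, because step 5 is expected to equilibrate them.
- Twofold reactions on the C2-symmetric compounds pass through the corresponding mono-derivatives, which are not numbered separately.

## Route

Step 1
Reactants: 1 4-hydroxyphenylacetonitrile
Product: 2 [4-(triisopropylsilyloxy)phenyl]acetonitrile
Conditions: iPr3SiCl, imidazole, DMF, rt
Reagents that add atoms: triisopropylsilyl chloride, CC(C)[Si](Cl)(C(C)C)C(C)C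
Why: Standard imidazole-mediated silylation of a phenol. The triisopropylsilyl ether is chosen because it should tolerate the amide base, the hydride and the hydrogenolysis ahead and still leave with fluoride at the end.

Step 2
Reactants: 2 [4-(triisopropylsilyloxy)phenyl]acetonitrile (2 equiv), 3 diethyl oxalate
Product: 5 3,4-dihydroxy-2,5-bis[4-(triisopropylsilyloxy)phenyl]hexa-2,4-dienedinitrile (bis-enol of the 3,4-dioxo dinitrile), via ethyl 3-cyano-2-oxo-3-arylpropanoate enolate 4 (not isolated)
Conditions: NaN(SiMe3)2 (4 equiv), THF, −78 °C → rt; then 1 M HCl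
Reagents that add atoms: none
Why: Twofold Claisen-type C-acylation of the benzylic nitrile anion by the oxalate, the classical condensation that leads to pulvinic acid precursors. Each acylation is driven by deprotonation of the acidic β-ketonitrile, and a non-nucleophilic amide base is used so that the aryl silyl ethers are not attacked.

Step 3
Reactants: 5 3,4-dihydroxy-2,5-bis[4-(triisopropylsilyloxy)phenyl]hexa-2,4-dienedinitrile, 6 benzyl alcohol (2 equiv)
Product: 7 (2E,4E)-3,4-bis(benzyloxy)-2,5-bis[4-(triisopropylsilyloxy)phenyl]hexa-2,4-dienedinitrile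
Conditions: PPh3 (2.4 equiv), iPrO2CN=NCO2iPr (2.4 equiv), THF, 0 °C → rt
Reagents that add atoms: none
Why: Twofold Mitsunobu etherification of a strongly acidic α-cyano enol, one molecule of 6 being consumed at each enol oxygen. Reaction at oxygen is expected because the carbon terminus is fully substituted, and the neutral conditions leave nitriles and silyl ethers alone. The 2E,4E geometry places each aryl group away from the other half of the chain.

Step 4
Reactants: 7 (2E,4E)-3,4-bis(benzyloxy)-2,5-bis[4-(triisopropylsilyloxy)phenyl]hexa-2,4-dienedinitrile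
Product: 9 (2E,4E)-3,4-bis(benzyloxy)-2,5-bis[4-(triisopropylsilyloxy)phenyl]hexa-2,4-dienedial, via bis-aldimine 8 (not isolated)
Conditions: iBu2AlH, CH2Cl2, −78 °C; aq. KNaC4H4O6; then AcOH/NaOAc buffer (pH 5), THF/H2O, 0 °C
Reagents that add atoms: water, O
Why: Partial reduction of a nitrile by iBu2AlH stops at the N-aluminio aldimine at low temperature, and mild hydrolysis releases the aldehyde. Water should attack the unhindered CH=N carbon faster than the fully substituted enol-ether carbon, so the benzyl enol ethers survive.

Step 5
Reactants: 9 (2E,4E)-3,4-bis(benzyloxy)-2,5-bis[4-(triisopropylsilyloxy)phenyl]hexa-2,4-dienedial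
Product: 11 4,5-bis(benzyloxy)-3,6-bis[4-(triisopropylsilyloxy)phenyl]benzene-1,2-diol, via cyclic acyloin 10 (not isolated)
Conditions: 3-benzyl-5-(2-hydroxyethyl)-4-methylthiazolium chloride (20 mol %), DBU (20 mol %), degassed THF, 50 °C, Ar
Reagents that add atoms: none
Why: Proposed new method: the thiazol-2-ylidene adds to one formyl group of 9 and proton transfer gives the Breslow intermediate, whose carbinol carbon is an acyl-anion equivalent; it attacks the second formyl carbon in a 6-exo-trig closure of ring B, forming the bond between the two future catechol carbons, and loss of the carbene releases the acyloin 10. Enolisation of 10 aromatises the ring to 11, which shuts off the retro-benzoin path and erases the one transient stereocentre, so no stereocontrol is needed. The closest known reaction type is the carbene-catalysed intramolecular benzoin condensation of dialdehydes to five- and six-membered cyclic acyloins; a closure that joins two enal carbonyls and ends in an arene has not been shown. Two selectivities are required. First, acyl-anion rather than homoenolate reactivity: the β-carbon of each enal is fully substituted and carries the benzyloxy donor, a thiazolium carbene with an amine base in an aprotic solvent is the combination that favours benzoin formation over β-protonation, and no alcohol solvent is present to trap an acyl azolium. Second, both formyl groups must lie on the inner side of the diene (2E,4E, s-cis about the central bond): this isomer is expected to be preferred because each aryl group avoids the other half of the chain, and the push-pull enal bonds can equilibrate by reversible conjugate addition of the carbene or the amidine, so that the one isomer able to cyclise is drained by the irreversible aromatisation. Benzyl and silyl ethers are inert to the carbene, and exclusion of air protects both the Breslow intermediate and the electron-rich catechol.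

Step 6
Reactants: 11 4,5-bis(benzyloxy)-3,6-bis[4-(triisopropylsilyloxy)phenyl]benzene-1,2-diol
Product: 12 1,2-bis(benzyloxy)-4,5-bis(tert-butyldimethylsilyloxy)-3,6-bis[4-(triisopropylsilyloxy)phenyl]benzene
Conditions: tBuMe2SiOTf, 2,6-lutidine, CH2Cl2, 0 °C → rt
Reagents that add atoms: tert-butyldimethylsilyl trifluoromethanesulfonate, CC(C)(C)[Si](C)(C)OS(=O)(=O)C(F)(F)F
Why: Silyl triflate with a hindered pyridine is the standard silylation for flanked phenols, and the smaller tert-butyldimethylsilyl group is chosen for the two neighbouring positions. The air-sensitive catechol is best silylated directly after step 5.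

Step 7
Reactants: 12 1,2-bis(benzyloxy)-4,5-bis(tert-butyldimethylsilyloxy)-3,6-bis[4-(triisopropylsilyloxy)phenyl]benzene
Product: 13 4,5-bis(tert-butyldimethylsilyloxy)-3,6-bis[4-(triisopropylsilyloxy)phenyl]benzene-1,2-diol
Conditions: H2 (1 atm), Pd/C, EtOAc, rt
Reagents that add atoms: none
Why: Hydrogenolysis of aryl benzyl ethers, to which aryl silyl ethers are inert in a neutral solvent. No alkene or epoxide is present yet, which is why this step precedes the acylation. The free and silylated oxygens are meta to each other, so silyl migration is not expected.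

Step 8
Reactants: 14 (E)-but-2-en-1-ol
Product: 15 [(2S,3S)-3-methyloxiran-2-yl]methanol
Conditions: Ti(OiPr)4 (5 mol %), L-(+)-diisopropyl tartrate (6 mol %), tBuOOH, 4 Å molecular sieves, CH2Cl2, −20 °C
Reagents that add atoms: tert-butyl hydroperoxide, CC(C)(C)OO
Why: Sharpless asymmetric epoxidation. The L-(+)-tartrate titanium catalyst converts E-2-alken-1-ols into the (2S,3S)-epoxy alcohols, and the trans relation follows from the E-alkene, so both stereocentres of each side chain are set here. Any minor enantiomer would later appear as a separable diastereomer of 21.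

Step 9
Reactants: 15 [(2S,3S)-3-methyloxiran-2-yl]methanol, 16 methyl bis(2,2,2-trifluoroethyl)phosphonoacetate
Product: 18 methyl (2Z)-3-[(2S,3S)-3-methyloxiran-2-yl]prop-2-enoate, via (2R,3S)-3-methyloxirane-2-carbaldehyde 17 (not isolated)
Conditions: (COCl)2, DMSO, CH2Cl2, −78 °C; Et3N; cold filtered solution of 17 added to 16, KN(SiMe3)2, 18-crown-6, THF, −78 °C
Reagents that add atoms: none
Why: Swern oxidation followed by the Still–Gennari variant of the Horner–Wadsworth–Emmons reaction, in which the electron-poor phosphonate and the crown-ether-separated potassium ion make elimination fast and kinetically Z-selective. The volatile aldehyde 17 is used in solution; it is not expected to epimerise because enolisation would require an alkylidene oxirane, and the change of descriptor at C2 from S to R is only a change of priorities.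

Step 10
Reactants: 18 methyl (2Z)-3-[(2S,3S)-3-methyloxiran-2-yl]prop-2-enoate
Product: 19 potassium (2Z)-3-[(2S,3S)-3-methyloxiran-2-yl]prop-2-enoate
Conditions: KOSiMe3, Et2O, 0 °C → rt; salt filtered and used at once
Reagents that add atoms: potassium trimethylsilanolate, C[Si](C)(C)[O-].[K+]
Why: Anhydrous silanolate cleavage of a methyl ester gives the carboxylate salt directly. The free Z-acid, which could lactonise by 5-exo opening of its own epoxide, is therefore never generated.

Step 11
Reactants: 13 4,5-bis(tert-butyldimethylsilyloxy)-3,6-bis[4-(triisopropylsilyloxy)phenyl]benzene-1,2-diol, 19 potassium (2Z)-3-[(2S,3S)-3-methyloxiran-2-yl]prop-2-enoate (3 equiv)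
Product: 21 4,5-bis(tert-butyldimethylsilyloxy)-3,6-bis[4-(triisopropylsilyloxy)phenyl]-1,2-phenylene bis[(2Z)-3-[(2S,3S)-3-methyloxiran-2-yl]prop-2-enoate], via mixed anhydride 20 (not isolated)
Conditions: 19, 2,4,6-Cl3C6H2COCl, THF, 0 °C; then 13, Et3N, DMAP (0.2 equiv), toluene, 0 °C → rt
Reagents that add atoms: none
Why: Yamaguchi esterification starting from the carboxylate salt: the mixed anhydride 20 transfers the enoyl group to the only two free hydroxyls of 13. Low temperature and sub-stoichiometric DMAP are meant to limit Z to E isomerisation by conjugate addition to the acylpyridinium.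

Step 12
Reactants: 21 4,5-bis(tert-butyldimethylsilyloxy)-3,6-bis[4-(triisopropylsilyloxy)phenyl]-1,2-phenylene bis[(2Z)-3-[(2S,3S)-3-methyloxiran-2-yl]prop-2-enoate]
Product: 22 4,5-dihydroxy-3,6-bis(4-hydroxyphenyl)-1,2-phenylene bis[(2Z)-3-[(2S,3S)-3-methyloxiran-2-yl]prop-2-enoate] (CNP0249450.1)
Conditions: HF·pyridine, pyridine, THF, 0 °C → rt
Reagents that add atoms: none
Why: Fluoride cleavage of four aryl silyl ethers, driven by Si–F bond formation. The pyridine-buffered reagent is not basic enough to cleave or isomerise the aryl enoates and should be too weakly acidic to open the acceptor-conjugated epoxides. Acyl migration is not possible because the free and acylated oxygens are meta to each other.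

## Compound list

1 | 4-hydroxyphenylacetonitrile | N#CCc1ccc(O)cc1 | starting material
2 | [4-(triisopropylsilyloxy)phenyl]acetonitrile | N#CCc1ccc(O[Si](C(C)C)(C(C)C)C(C)C)cc1 | intermediate
3 | diethyl oxalate | CCOC(=O)C(=O)OCC | starting material
4 | ethyl 3-cyano-2-oxo-3-[4-(triisopropylsilyloxy)phenyl]propanoate (present as its sodium enolate; no fixed configuration) | CCOC(=O)C(=O)C(C#N)c1ccc(O[Si](C(C)C)(C(C)C)C(C)C)cc1 | intermediate (not isolated)
5 | 3,4-dihydroxy-2,5-bis[4-(triisopropylsilyloxy)phenyl]hexa-2,4-dienedinitrile (bis-enol of the 3,4-dioxo dinitrile; enol geometry labile) | N#CC(c1ccc(O[Si](C(C)C)(C(C)C)C(C)C)cc1)=C(O)C(O)=C(c1ccc(O[Si](C(C)C)(C(C)C)C(C)C)cc1)C#N | intermediate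
6 | benzyl alcohol | OCc1ccccc1 | starting material
7 | (2E,4E)-3,4-bis(benzyloxy)-2,5-bis[4-(triisopropylsilyloxy)phenyl]hexa-2,4-dienedinitrile | N#C/C(c1ccc(O[Si](C(C)C)(C(C)C)C(C)C)cc1)=C(OCc1ccccc1)\C(OCc1ccccc1)=C(c1ccc(O[Si](C(C)C)(C(C)C)C(C)C)cc1)/C#N | intermediate
8 | (2E,4E)-3,4-bis(benzyloxy)-2,5-bis[4-(triisopropylsilyloxy)phenyl]hexa-2,4-diene-1,6-diimine (formed as its N-aluminium derivative) | N=C/C(c1ccc(O[Si](C(C)C)(C(C)C)C(C)C)cc1)=C(OCc1ccccc1)\C(OCc1ccccc1)=C(c1ccc(O[Si](C(C)C)(C(C)C)C(C)C)cc1)/C=N | intermediate (not isolated)
9 | (2E,4E)-3,4-bis(benzyloxy)-2,5-bis[4-(triisopropylsilyloxy)phenyl]hexa-2,4-dienedial | O=C/C(c1ccc(O[Si](C(C)C)(C(C)C)C(C)C)cc1)=C(OCc1ccccc1)\C(OCc1ccccc1)=C(c1ccc(O[Si](C(C)C)(C(C)C)C(C)C)cc1)/C=O | intermediate (key-step precursor)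
10 | 3,4-bis(benzyloxy)-6-hydroxy-2,5-bis[4-(triisopropylsilyloxy)phenyl]cyclohexa-2,4-dien-1-one (racemic, transient) | O=C1C(c2ccc(O[Si](C(C)C)(C(C)C)C(C)C)cc2)=C(OCc2ccccc2)C(OCc2ccccc2)=C(c2ccc(O[Si](C(C)C)(C(C)C)C(C)C)cc2)C1O | intermediate (not isolated)
11 | 4,5-bis(benzyloxy)-3,6-bis[4-(triisopropylsilyloxy)phenyl]benzene-1,2-diol | Oc1c(O)c(-c2ccc(O[Si](C(C)C)(C(C)C)C(C)C)cc2)c(OCc2ccccc2)c(OCc2ccccc2)c1-c1ccc(O[Si](C(C)C)(C(C)C)C(C)C)cc1 | intermediate (key-step product)
12 | 1,2-bis(benzyloxy)-4,5-bis(tert-butyldimethylsilyloxy)-3,6-bis[4-(triisopropylsilyloxy)phenyl]benzene | CC(C)(C)[Si](C)(C)Oc1c(O[Si](C)(C)C(C)(C)C)c(-c2ccc(O[Si](C(C)C)(C(C)C)C(C)C)cc2)c(OCc2ccccc2)c(OCc2ccccc2)c1-c1ccc(O[Si](C(C)C)(C(C)C)C(C)C)cc1 | intermediate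
13 | 4,5-bis(tert-butyldimethylsilyloxy)-3,6-bis[4-(triisopropylsilyloxy)phenyl]benzene-1,2-diol | CC(C)(C)[Si](C)(C)Oc1c(O[Si](C)(C)C(C)(C)C)c(-c2ccc(O[Si](C(C)C)(C(C)C)C(C)C)cc2)c(O)c(O)c1-c1ccc(O[Si](C(C)C)(C(C)C)C(C)C)cc1 | intermediate
14 | (E)-but-2-en-1-ol | C/C=C/CO | starting material
15 | [(2S,3S)-3-methyloxiran-2-yl]methanol | C[C@@H]1O[C@H]1CO | intermediate
16 | methyl bis(2,2,2-trifluoroethyl)phosphonoacetate | COC(=O)CP(=O)(OCC(F)(F)F)OCC(F)(F)F | starting material
17 | (2R,3S)-3-methyloxirane-2-carbaldehyde | C[C@@H]1O[C@H]1C=O | intermediate (not isolated)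
18 | methyl (2Z)-3-[(2S,3S)-3-methyloxiran-2-yl]prop-2-enoate | C[C@@H]1O[C@H]1/C=C\C(=O)OC | intermediate
19 | potassium (2Z)-3-[(2S,3S)-3-methyloxiran-2-yl]prop-2-enoate | C[C@@H]1O[C@H]1/C=C\C(=O)[O-].[K+] | intermediate
20 | (2Z)-3-[(2S,3S)-3-methyloxiran-2-yl]prop-2-enoic 2,4,6-trichlorobenzoic anhydride | C[C@@H]1O[C@H]1/C=C\C(=O)OC(=O)c1c(Cl)cc(Cl)cc1Cl | intermediate (not isolated)
21 | 4,5-bis(tert-butyldimethylsilyloxy)-3,6-bis[4-(triisopropylsilyloxy)phenyl]-1,2-phenylene bis[(2Z)-3-[(2S,3S)-3-methyloxiran-2-yl]prop-2-enoate] | C[C@@H]1O[C@H]1/C=C\C(=O)Oc1c(OC(=O)/C=C\[C@@H]2O[C@H]2C)c(-c2ccc(O[Si](C(C)C)(C(C)C)C(C)C)cc2)c(O[Si](C)(C)C(C)(C)C)c(O[Si](C)(C)C(C)(C)C)c1-c1ccc(O[Si](C(C)C)(C(C)C)C(C)C)cc1 | intermediate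
22 | 4,5-dihydroxy-3,6-bis(4-hydroxyphenyl)-1,2-phenylene bis[(2Z)-3-[(2S,3S)-3-methyloxiran-2-yl]prop-2-enoate] | C[C@@H]1O[C@H]1/C=C\C(=O)Oc1c(OC(=O)/C=C\[C@@H]2O[C@H]2C)c(-c2ccc(O)cc2)c(O)c(O)c1-c1ccc(O)cc1 | target

## Step count and least certain steps

Total step count: 12. Longest linear sequence: 9 steps (steps 1 to 7, 11 and 12, from 1). The acyl fragment takes 3 steps (8 to 10).

**Step 5 (key step, proposed new method).**
- What may go wrong: carbene addition to the hindered α-aryl enal may be too slow. The Breslow intermediate may react as a homoenolate, with β-protonation by the acidic catechol product followed by acyl transfer to that product. Aerial oxidation of the intermediate or of the catechol is a further risk.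

**Step 3.**
- What may go wrong: the ambident enolate may be benzylated at carbon, the second etherification may stall, or a mixture of enol-ether geometries may form.
- Fallback, from 5 back to 7: the bis-enol is converted with oxalyl chloride and catalytic dimethylformamide into the bis(vinylogous acyl chloride) 3,4-dichloro-2,5-bis[4-(triisopropylsilyloxy)phenyl]hexa-2,4-dienedinitrile F1. Addition–elimination of 6 (two equivalents, Et3N, catalytic DABCO, MeCN) then forms the C–O bonds at the electrophilic carbon, so the site-selectivity question disappears, and the reversible addition should favour the less crowded 2E,4E isomer 7.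

**Step 11.**
- What may go wrong: Z to E isomerisation of the enoyl unit through reversible DMAP addition, incomplete second acylation at the crowded position, and lactonisation of 19 before it is activated.
- Fallback, from 17 (made from 15 as in step 9) and 13 back to 21: homologation of 17 with dimethyl (1-diazo-2-oxopropyl)phosphonate (K2CO3, MeOH) gives (2S,3S)-2-ethynyl-3-methyloxirane F2, kept in solution. Treatment with nBuLi and then CO2 gives (4S,5S)-4,5-epoxyhex-2-ynoic acid F3, which can neither lactonise nor isomerise. Carbodiimide coupling with 13 (dicyclohexylcarbodiimide, CH2Cl2, 0 °C) gives 4,5-bis(tert-butyldimethylsilyloxy)-3,6-bis[4-(triisopropylsilyloxy)phenyl]-1,2-phenylene bis[3-[(2S,3S)-3-methyloxiran-2-yl]prop-2-ynoate] F4. Semi-hydrogenation over Pd/CaCO3 poisoned with Pb(OAc)2 and quinoline then forms both Z-alkenes by syn addition and gives 21.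

**Step 12.**
- What may go wrong: the triisopropylsilyl ethers may cleave slowly, and the long exposure this forces may lead to epoxide opening by HF.
- Fallback, from 11 back to 22: Bu4NF removes the triisopropylsilyl groups of 11 to give 4,5-bis(benzyloxy)-3,6-bis(4-hydroxyphenyl)benzene-1,2-diol F5. Et3SiCl and imidazole give 1,2-bis(benzyloxy)-4,5-bis(triethylsilyloxy)-3,6-bis[4-(triethylsilyloxy)phenyl]benzene F6. Hydrogenolysis as in step 7 gives 4,5-bis(triethylsilyloxy)-3,6-bis[4-(triethylsilyloxy)phenyl]benzene-1,2-diol F7. Esterification with 19 as in step 11 gives 4,5-bis(triethylsilyloxy)-3,6-bis[4-(triethylsilyloxy)phenyl]-1,2-phenylene bis[(2Z)-3-[(2S,3S)-3-methyloxiran-2-yl]prop-2-enoate] F8. The triethylsilyl aryl ethers should then fall to pyridine-buffered HF·pyridine at −20 °C, far below the conditions needed for the bulkier groups, to give 22.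

## Further compounds

F1 | step 3 | 3,4-dichloro-2,5-bis[4-(triisopropylsilyloxy)phenyl]hexa-2,4-dienedinitrile (geometry not controlled) | N#CC(c1ccc(O[Si](C(C)C)(C(C)C)C(C)C)cc1)=C(Cl)C(Cl)=C(c1ccc(O[Si](C(C)C)(C(C)C)C(C)C)cc1)C#N
F2 | step 11 | (2S,3S)-2-ethynyl-3-methyloxirane | C[C@@H]1O[C@H]1C#C
F3 | step 11 | (4S,5S)-4,5-epoxyhex-2-ynoic acid | C[C@@H]1O[C@H]1C#CC(=O)O
F4 | step 11 | 4,5-bis(tert-butyldimethylsilyloxy)-3,6-bis[4-(triisopropylsilyloxy)phenyl]-1,2-phenylene bis[3-[(2S,3S)-3-methyloxiran-2-yl]prop-2-ynoate] | C[C@@H]1O[C@H]1C#CC(=O)Oc1c(OC(=O)C#C[C@@H]2O[C@H]2C)c(-c2ccc(O[Si](C(C)C)(C(C)C)C(C)C)cc2)c(O[Si](C)(C)C(C)(C)C)c(O[Si](C)(C)C(C)(C)C)c1-c1ccc(O[Si](C(C)C)(C(C)C)C(C)C)cc1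
F5 | step 12 | 4,5-bis(benzyloxy)-3,6-bis(4-hydroxyphenyl)benzene-1,2-diol | Oc1c(O)c(-c2ccc(O)cc2)c(OCc2ccccc2)c(OCc2ccccc2)c1-c1ccc(O)cc1
F6 | step 12 | 1,2-bis(benzyloxy)-4,5-bis(triethylsilyloxy)-3,6-bis[4-(triethylsilyloxy)phenyl]benzene | CC[Si](CC)(CC)Oc1c(O[Si](CC)(CC)CC)c(-c2ccc(O[Si](CC)(CC)CC)cc2)c(OCc2ccccc2)c(OCc2ccccc2)c1-c1ccc(O[Si](CC)(CC)CC)cc1
F7 | step 12 | 4,5-bis(triethylsilyloxy)-3,6-bis[4-(triethylsilyloxy)phenyl]benzene-1,2-diol | CC[Si](CC)(CC)Oc1c(O[Si](CC)(CC)CC)c(-c2ccc(O[Si](CC)(CC)CC)cc2)c(O)c(O)c1-c1ccc(O[Si](CC)(CC)CC)cc1
F8 | step 12 | 4,5-bis(triethylsilyloxy)-3,6-bis[4-(triethylsilyloxy)phenyl]-1,2-phenylene bis[(2Z)-3-[(2S,3S)-3-methyloxiran-2-yl]prop-2-enoate] | C[C@@H]1O[C@H]1/C=C\C(=O)Oc1c(OC(=O)/C=C\[C@@H]2O[C@H]2C)c(-c2ccc(O[Si](CC)(CC)CC)cc2)c(O[Si](CC)(CC)CC)c(O[Si](CC)(CC)CC)c1-c1ccc(O[Si](CC)(CC)CC)cc1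
A1 | alternative 1 | 4,5-dimethoxy-3,6-bis(4-methoxyphenyl)-1,2-benzoquinone | O=C1C(=O)C(c2ccc(OC)cc2)=C(OC)C(OC)=C1c1ccc(OC)cc1
A2 | alternative 1 | 3,6-bis(4-methoxyphenyl)benzene-1,2-diol | Oc1c(O)c(-c2ccc(OC)cc2)ccc1-c1ccc(OC)cc1
A3 | alternative 1 | 2,5-dihydroxy-3,6-bis(4-methoxyphenyl)-1,4-benzoquinone | O=C1C(O)=C(c2ccc(OC)cc2)C(=O)C(O)=C1c1ccc(OC)cc1
A4 | alternative 2 | 4,5-bis(tert-butyldimethylsilyloxy)-3,6-bis[4-(tert-butyldimethylsilyloxy)phenyl]-1,2-phenylene bis[(2Z)-3-[(2S,3S)-3-methyloxiran-2-yl]prop-2-enoate] | C[C@@H]1O[C@H]1/C=C\C(=O)Oc1c(OC(=O)/C=C\[C@@H]2O[C@H]2C)c(-c2ccc(O[Si](C)(C)C(C)(C)C)cc2)c(O[Si](C)(C)C(C)(C)C)c(O[Si](C)(C)C(C)(C)C)c1-c1ccc(O[Si](C)(C)C(C)(C)C)cc1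
A5 | alternative 2 | 4,5-bis(tert-butyldimethylsilyloxy)-3,6-bis[4-(tert-butyldimethylsilyloxy)phenyl]-1,2-phenylene bis[(2Z,4E)-hexa-2,4-dienoate] | C/C=C/C=C\C(=O)Oc1c(OC(=O)/C=C\C=C\C)c(-c2ccc(O[Si](C)(C)C(C)(C)C)cc2)c(O[Si](C)(C)C(C)(C)C)c(O[Si](C)(C)C(C)(C)C)c1-c1ccc(O[Si](C)(C)C(C)(C)C)cc1
A6 | alternative 3 | 2,5-bis[4-(triisopropylsilyloxy)phenyl]-3,6-dihydroxy-1,4-benzoquinone | O=C1C(c2ccc(O[Si](C(C)C)(C(C)C)C(C)C)cc2)=C(O)C(=O)C(c2ccc(O[Si](C(C)C)(C(C)C)C(C)C)cc2)=C1O
A7 | alternative 3 | S-ethyl 3-[4-(triisopropylsilyloxy)phenyl]-2-oxopropanethioate | CCSC(=O)C(=O)Cc1ccc(O[Si](C(C)C)(C(C)C)C(C)C)cc1
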